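The stop is the easy step: the autumn run reads 0 % of starting material at 0.667 h, and the flask gets 2.0 h for twice that charge on the same catalyst, so its starting material should be consumed well before the asked time, provided the reagent lasts.

in all of them: free catalyst 24 mM
- autumn: starting material 0.10 M; reagent 0.21 M; run made earlier
- dusk: starting material 0.40 M; reagent 0.21 M; run made earlier
- flask: starting material 0.20 M; reagent 0.210 M; time 2.0 h

| run | time / h | target / % | starting material / % |
|---|---|---|---|
| autumn | 0.667 | 62.8 | 0 |
| autumn | 1.33 | 63.7 | 1.7 |
| autumn | 2.00 | 62.4 | 0 |
| autumn | 2.50 | 63.8 | 0.7 |
| dusk | 0.200 | 6.8 | 2.7 |
| dusk | 0.417 | 6.7 | 2.0 |
| dusk | 1.00 | 4.9 | 0.9 |
| dusk | 2.50 | 4.6 | 0.8 |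

(standard deviation of a reading: 1 percentage point)

- percentages count the starting material that a species holds: one side product counts as two
- reactions considered so far: reagent + free catalyst -> catalyst intermediate A; starting material + catalyst intermediate A <-> catalyst intermediate B; catalyst intermediate B -> catalyst intermediate C; catalyst intermediate C -> free catalyst + target; starting material + target -> side product
- the reaction counts as stopped when no species that holds the starting material changes by six tenths of a point or more over the second half of the time

- the state of affairs at 2.0 h: stopped, and by what, or still going (it is still moving / forward and back rates have come level / the reagent has run out first / no working catalyst is left / all of the starting material has reacted)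
- the target standing at 2.0 h, as a percentage of the starting material charged

The yield is better counted as a fraction left, because target formed by the catalyst is then burnt by starting material to side product. My own reckoning takes the logarithm of the fraction kept as falling in step with the charge, and calls the burn load the natural logarithm of one over the fraction kept, per molar of charge. The autumn readings average 63.2 %, which gives a load of 4.59 /M.

The bound from above is that autumn figure, read from the smaller charge, since the dusk run with the larger charge kept less. The dusk run, with its first target reading of 6.8 %, gives a higher load of 6.72 /M, which applied to the flask gives a bound from below of 26.1 %. Autumn's load puts the flask at 39.9 %. One reagent goes with each target ever made and one more with each catalyst held as catalyst intermediate A, so the flask should take 0.164 M, less than its 0.210 M, and starting material should be the limiting reagent. The same count on the dusk run comes to 0.238 M, more than its 0.21 M, so the dusk load holds a reagent shortage besides the burn and serves as a bound, not as an estimate.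

The forecast says all of the starting material has reacted and 48 %, on these grounds: “Fitting autumn's 63%, a catalytic rate first-order in starting material predicts about 47%, and a zero-order rate about 50%”. That lies inside the bracket, 8.1 percentage points above my figure.

The flask gives: all of the starting material has reacted, with target at 42.9 %.

    reagent + free catalyst → catalyst intermediate A (k = 8.90 /M/s)
    starting material + catalyst intermediate A ⇌ catalyst intermediate B (K = 50.0 /M, k = 0.630 /M/s)
    catalyst intermediate B → catalyst intermediate C (k = 0.130 /s)
    catalyst intermediate C → free catalyst + target (k = 0.130 /s)
    starting material + target → side product (k = 0.0800 /M/s)

The burn of target by starting material is the reason for the shortfall: the same flask without that step holds 100 % of target against 42.9 %. The flask's own burn load comes to 4.23 /M against the 4.59 /M read from the autumn run. Carried to the neighbour flask charged with 0.12 M of starting material, autumn's load gives 57.6 %, and that neighbour stands at 58.6 %.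

All runs come from a simulation for an exercise; the scatter is artificial.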